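A share that looks flat over the first minutes is easily taken for a constant of the flask.

all flasks: substrate 49 mM; second nucleophile 245 mM
- violet: first nucleophile 49 mM; the very flask that is asked about, followed so far
- flask: first nucleophile 49.0 mM; time 40 min

violet run (percent of the substrate charged)

| time / min | other capture product / % | target / % | substrate / % |
|---|---|---|---|
| 0.417 | 2 | 6 | 97 |
| 0.667 | 2 | 7 | 92 |
| 1.33 | 4 | 14 | 83 |
| 2.50 | 7 | 19 | 72 |
| 5.00 | 12 | 36 | 51 |

(each reading ± 2 percentage points)



1. share of other capture product in other capture product plus target at 15 s
2. share of other capture product in other capture product plus target at 40 min
3. which of other capture product and target there is more of at 40 min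

Two views meet over the violet run. A colleague holds a frozen partition. At 5.00 min the readings give 12 % of other capture product and 36 % of target, a share of 25.0 %, and he keeps that share to the end.

I hold a draining partition. I assume that target comes from first nucleophile and other capture product from second nucleophile, which I hold at its charge. Up to that reading, first nucleophile averaged about 82.0 % of its charge. So the reading's ratio of 3.00 becomes 3.66. This is my reading of the capture ratio, the target made per other capture product made at full first nucleophile, a selectivity factor at the charged amounts.

Now I replace the falling curve by its mean. In this flask substrate and first nucleophile are charged alike, so on my assumption the fraction of first nucleophile left at the end equals the fraction q that went to other capture product. Its mean lies halfway between full charge and q. Then q is one over one plus the capture ratio times that mean, which gives 29.7 %. If the fall continues as read, 0.458 % of substrate remains at 40 min, so my share in this flask is about q, with target ahead.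

The forecast stands on my side, slightly higher: 24 % at 15 s, 32 % at 40 min, target ahead. It adds: “Later conversion of target to other product is untested.”

The flask gives 20.2 % at 15 s and 63.8 % at 40 min, with other capture product ahead.

    substrate → intermediate (k = 0.141 /min)
    second nucleophile + target → over-reaction product (k = 0.209 /M/min)
    second nucleophile + intermediate → other capture product (k = 128 /M/min)
    first nucleophile + intermediate → target (k = 2580 /M/min)

At 4.00 min this flask's share is 24.9 %, near the colleague's frozen share. At 40 min the flask holds 28.9 % of other capture product, close to q, but 16.4 % of target beside 54.4 % of over-reaction product. In a neighbour flask with 610 mM of second nucleophile and the other charges as in the recipe, the capture ratio scales down to 1.47. The same mean gives q as 47.9 %. That neighbour ends with 46.0 % of other capture product.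

The readings are simulated with made-up constants; noise was put on by code.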